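Decide whether more Z buys D in a 50 min run: bracket the answer first, then count turnovers.

the same everywhere: Q 1.1 M

| flask | Z | remark | time |
|---|---|---|---|
| zeta | 8.8 mM | run made earlier |  |
| alpha | 45 mM | run made earlier |  |
| teal | 15 mM |  | 50 min |
| violet | 25 mM |  | 50 min |
| green | 40 mM |  | 50 min |
| ochre | 60 mM |  | 50 min |

- zeta (time / min: D / %): 4.00: 7.9; 10.0: 19.2; 20.0: 33.3; 50.0: 51.3
- alpha (time / min: D / %): 4.00: 19.3; 10.0: 36.9; 20.0: 49.0; 50.0: 54.8

(each reading ± 1 percentage point)

- amount of D at the end, in percent of the Q charged for teal, violet, green, ochre, in this order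
- the shape of the row from first to last (falls all the way / falls, then rises / hardly changes / rises, then falls / rises all the way)

- reactions considered so far: Q + Z <-> D + Z; D <-> L; L <-> Q
- "hardly changes" means that all values lie within two and a half points (for a concentration: within two and a half percent of the largest)

1. Set the ceiling. Alpha reads 54.8% at 50.0 min, after 49.0% at 20.0 min; call that last reading the plateau, with 1 percentage point of scatter on it.

2. Set the floor. Each new flask holds more Z than zeta, so expect at least zeta's 51.3%. This bracket is 3.5 points wide: too wide to call the row flat.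

3. Tighten it. Define the gap as plateau minus D, and read how fast it closes: 0.0605 min⁻¹ in zeta between 20.0 min and 50.0 min, 0.114 min⁻¹ in alpha between 4.00 min and 10.0 min. Alpha holds 5.11 times zeta's Z, yet closes about twice as fast.

4. Write Z as z, its fraction of the Q charged: 0.800% in zeta, 4.09% in alpha. Call b the turnover rate, the closing rate gained per unit of z, a turnover frequency: 1.63 min⁻¹.

5. Count the extra turnovers n: b times the z above zeta's, times the time. Shrink zeta's gap by exp(-n). Teal gets n = 0.459, so D = 52.6%. Ochre gets n = 3.79, so D = 54.7%.

6. Commit: the row spans 2.1 points, inside the margin, so it hardly changes.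

7. Hold the forecast against this: from “a simple approach to a plateau” it gives 53.2%, 54.6%, 55%, 54.9%, hardly changes, its third point standing 0.2 points above the ceiling, and its first above my teal figure.

The flask gives 52.7%, 54.2%, 54.9%, 55.1%: hardly changes.

    Q + Z ⇌ D + Z, rate k1*[Q]*[Z] forward; the back reaction follows from the equilibrium constant (K = 2.30, k = 0.0250 L mol⁻¹ s⁻¹)
    D ⇌ L (K = 0.380, k = 0.00360 s⁻¹)
    L ⇌ Q (k = 4.90 × 10⁻⁴ s⁻¹)

In teal, the forward half-life of D to L alone, 3.2 min, is short against the 50 min run and against the 31 min of Q to D alone. Teal at 50.0 min holds L at 20.1% beside D at 52.7%, with Q at 27.2%; that L to D ratio of 0.381 matches the equilibrium constant of D to L, 0.38. Carry b to violet: n = 1.20 gives D = 53.7%, and violet stands at 54.2%.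

The runs were generated by integration for substances that don't exist.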